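## Structural features

The target is a germacranolide. A ten-membered carbocycle (C1–C10) is fused through C6–C7 to an α,β-unsaturated γ-lactone (O on C6, C7=C11, C12=O). C7=C11 is therefore a tetrasubstituted alkene bearing four different carbon groups: C6, C8, C12 and the acetoxymethyl carbon C13. The ring carries a trans-epoxide at C1–C10 (methyl C14 on C10) and a cis-epoxide at C4–C5 (methyl C15 on C4); these are the oxidised forms of a 1(10)E and a 4Z trisubstituted alkene. C8 bears the ester of (S)-2-methyloxirane-2-carboxylic acid. C4, C5 and C6 are contiguous stereocentres, C8 is separated from C6 only by the sp2 carbon C7, and C10/C1 lie one methylene (C9) from C8; the configuration is 1R,4R,5S,6S,8S,10R,2'S. Fragile groups are the three epoxides (acid, transannular opening), the allylic primary acetate and, above all, H6: it is the γ-hydrogen of the butenolide and lies β to the C5 epoxide oxygen, so base can racemise C6 or open the epoxide by elimination. The real difficulty lies in three points: closing a ten-membered ring that holds one E and one Z trisubstituted alkene, building the C7=C11 alkene with control of which CH2O group ends up in the lactone, and placing two epoxides on defined faces. The key step exploits C4=C5: C4 carries the methyl group and the bond to the plain methylene C3, which is what coupling of a (Z)-2-iodoalkene at C4 with a primary alkylborane at C3 delivers with retention of geometry.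

## Logic of the disconnections

28 is cut at the C8–O acyl bond into 24 and 26. The epoxy acid is the most electrophile-sensitive part and comes last; this also leaves the C8 hydroxyl free for the step before. The forward step needs an esterification mild enough for a base-sensitive butenolide. 26 comes from 25 by oxidation of the CH2OH group without touching the stereocentre.

24 is cut at the two C–O bonds of the C4–C5 epoxide, giving 23. On a model with H6 in the plane of C4=C5 (allylic 1,3-strain), the exposed face of this alkene is syn to the lactone oxygen, and attack there would give the 4,5-diastereomer. The required face is syn to C7/C8, where the C8 hydroxyl sits, so the oxygen is delivered from that hydroxyl. The forward step needs a metal-directed epoxidation that is faster than oxidation of the carbinol.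

23 goes back to 22 (O–Si bond) and 22 to 21 (C–O bonds of the C1–C10 epoxide). This epoxide is installed while O8 still carries the bulky silyl group, which should hold C14 on the opposite side and leave the peripheral face open. The forward step needs an electrophilic oxidant that distinguishes C1=C10 from C4=C5, which is deactivated by the allylic lactone oxygen.

21 is cut at the C12=O bond to 20 and 20 at the acetyl C–O bond to 19. The lactone carbonyl is introduced only after ring closure because a butenolide with its acidic H6 would not survive the basic coupling medium. The forward step needs an allylic oxidation that prefers the ring CH2 next to oxygen over the tertiary C6–H. C13 is carried as the free alcohol rather than as an aryl-methyl ether, because oxidative removal of such a group by a quinone would expose the dihydrofuran to dehydrogenation to a furan.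

19 is cut at C3–C4, giving 17. This removes the ten-membered ring and leaves a dihydrofuran with two side chains whose alkene geometries are already fixed. The forward step needs hydroboration of one alkene out of five and ring closure in preference to oligomerisation.

17 is cut at the O–C12 bond, giving 16, in which C12 and C13 are the two equivalent CH2 groups of an oxetane. Only the CH2 cis to C6 can be reached by the C6 hydroxyl, so the two carbons are told apart by geometry and C13 is released as the free alcohol. The forward step needs activation of the oxetane without ionising the doubly allylic C6–O bond.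

16 is cut at C4–I and C5–H to the alkyne 14, and 14 at the C6–H bond to the ketone 13. The iodoalkene is made from a propargylic alcohol and not from an aldehyde on C6: that aldehyde would be a 2,5-dihydrofuran-2-carbaldehyde, which is easily epimerised and is an isomer of a furfuryl alcohol. The forward steps need a trans-hydrometalation directed by the C6 hydroxyl and a reagent-controlled ketone reduction that sets C6.

13 is cut at C6–C7 into 9 and 11; 11 comes from 10 by amide formation. This splits off a four-carbon acyl unit and leaves an alkenyl bromide as the nucleophile precursor. The forward step needs bromine–lithium exchange in the presence of a diene and a clean mono-acylation.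

9 is cut at C1–C2 to 8, and 8 at C10–CH3 and C1–I to the terminal alkyne 6. The E-trisubstituted alkene is set by a syn-carbometalation rather than by addition of a pentadienyl metal, which would give neither secure regiochemistry nor control at C8. The forward steps need a coupling that selects the alkenyl iodide over the alkenyl bromide, and a Lewis-acidic aluminium reagent that leaves the oxetane closed.

6 goes back to 5 (O–Si) and 5 is cut at C8–C9 to 4. This is where C8 is set, by a catalyst-controlled propargylation instead of an uncontrolled allyl-metal addition. The forward step needs face selection on a hindered α-bromo enal.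

4 is cut at C7–C8 to 2, and 2 at C7=C11 to 1. The tetrasubstituted alkene is thus made at the start from a symmetric ketone, so no alkene geometry has to be controlled; the two bromines serve in turn as handles for C8 and C6. The forward steps need a lithium carbenoid that lives long enough to be formylated.

## Other disconnections considered

Alternative 1: The cut is the C5–C10 bond of a bicyclic six–six progenitor. In the forward key step a C5 alkoxide expels an anti-periplanar C1 mesylate (Grob fragmentation), which breaks C5–C10 and gives the E C1=C10 alkene and a C5 ketone in A1.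
- In favour: the ring arises from a fragmentation, so there is no entropic penalty and no high dilution, and the E geometry follows stereospecifically from the ring fusion. On ring formation and on this alkene the alternative is better than the chosen plan.
- Against it here: A1 carries a ketone at C5 and a tertiary alcohol at C4, whereas the target needs a cis-epoxide there. Converting an α-hydroxy ketone into the Z-alkene or the epoxide takes several redox and elimination steps on a ring prone to transannular reaction between C1=C10 and C5=O. The butenolide (C11–C13) must then be annulated onto three contiguous, differently protected carbinols. The bicyclic precursor needs extra stereocentres that are destroyed.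
- Comparison: on structure, the chosen plan has the whole carbon skeleton and both alkenes in place at ring closure and A1 does not. On mechanism, the fragmentation is the more dependable ring-forming event. On step economy, the alternative is clearly longer after the key step.

Alternative 2: The cut is C9–C10. In the forward key step Ni(cod)2, PBu3 and Et3B join a tethered alkyne carbon (C10) to the CH2 of a terminal epoxide (C9) with hydrogen delivered to C1, giving the E-alkene and the free C8 hydroxyl in A2.
- In favour: C8 takes its configuration from an enantiopure epoxide, so no asymmetric addition is needed. The free C8 hydroxyl is exactly the handle the directed C4–C5 epoxidation needs, without a desilylation. On these two points the alternative is equal or better. The medium is neutral.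
- Against it here: the coupling is best established for small rings and for large macrocycles; a ten-membered ring with a Z-alkene inside is uncertain. Which alkyne carbon bonds rests only on the tether for a methyl alkyne. A2 has C7 as a protected carbinol, so the entire butenolide must be built afterwards through a C7 ketone flanked by two oxygenated stereocentres, followed by a hindered tetrasubstituted olefination.
- Comparison: on structure, less of the skeleton is present at ring closure. On mechanism, both plans close the ring at a metal with geometric control and are about equal. On step economy, the alternative is shorter before the key step and longer after it, and longer overall.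

Alternative 3: The cut is C1–C2. In the forward key step a nickel–bipyridine catalyst with Mn couples an E-alkenyl iodide (C1) with a primary alkyl iodide (C2) in one molecule to give A3, which has the same structure as 21.
- In favour: the lactone carbonyl and the acetate are present at ring closure, so the allylic oxidation of step 14 disappears, and the medium is not basic, so the butenolide is tolerated. On oxidation-state economy the alternative is better. Retention of the E geometry is equal.
- Against it here: the Z-C4=C5 unit with its C2–C3 chain must be made first, most simply by an intermolecular version of the coupling used here as the key step, so nothing is saved before ring closure. Low-valent nickel can ionise the allylic acetate. The primary radical can be reduced or add to the unsaturated lactone. Ten-membered closures of this kind have less precedent than B-alkyl Suzuki closures. The base-sensitive butenolide has to be carried through more steps.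
- Comparison: on structure, the ring and skeleton are the same, with two steps fewer after closure. On mechanism, the radical–nickel pathway raises more chemoselectivity questions. On step economy, the two plans are about equal.

Key step: step 12

Assumption: atoms carry germacrane numbers (ring C1–C10, C11–C13 on C7, C14 on C10, C15 on C4), and in the closed ring H6 is taken to lie in the plane of C4=C5 (allylic 1,3-strain), so that the exposed face of C4=C5 is the one syn to the lactone oxygen.

## Route

Step 1
Reactants: 1 oxetan-3-one
Product: 2 3-(dibromomethylidene)oxetane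
Conditions: CBr4, PPh3, CH2Cl2, 0 °C
Reagents that add atoms: carbon tetrabromide (BrC(Br)(Br)Br)
Why: Ramirez dibromo-olefination (first stage of the Corey–Fuchs sequence); the strained, unhindered ketone should react readily with Ph3P=CBr2, and the product is symmetric, so the later tetrasubstituted C7=C11 alkene needs no geometric control.

Step 2
Reactants: 2 3-(dibromomethylidene)oxetane
Product: 4 2-bromo-2-(oxetan-3-ylidene)acetaldehyde, via lithium carbenoid 3 (not isolated)
Conditions: n-BuLi, THF/Et2O, −105 °C; DMF, −105 → −78 °C; aq NH4Cl
Reagents that add atoms: N,N-dimethylformamide (CN(C)C=O)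
Why: Bromine–lithium exchange gives an α-bromoalkenyllithium that cannot undergo Fritsch–Buttenberg–Wiechell migration without forming a cyclic alkyne, so it should persist at −105 °C and be formylated by DMF (C7–C8 bond); the two bromines are equivalent and an oxetane is inert to organolithiums in the absence of a Lewis acid.

Step 3
Reactants: 4 2-bromo-2-(oxetan-3-ylidene)acetaldehyde
Product: 5 (2S)-1-bromo-1-(oxetan-3-ylidene)pent-4-yn-2-ol
Conditions: allenyl-B(pin), (S)-TRIP phosphoric acid (10 mol %), 4 Å MS, toluene, −20 °C
Reagents that add atoms: allenylboronic acid pinacol ester (C=C=CB1OC(C)(C)C(C)(C)O1)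
Why: Chiral-phosphoric-acid-catalysed propargylation of an aldehyde with an allenylboronate through a closed six-membered transition state (SE2'); the (S)-acid is chosen to direct attack to the Si face of the formyl group, which sets C8 as S and forms C8–C9, and the product remains a borate until neutral work-up, so the new hydroxyl does not meet the oxetane under acid.

Step 4
Reactants: 5 (2S)-1-bromo-1-(oxetan-3-ylidene)pent-4-yn-2-ol
Product: 6 tert-butyl{[(2S)-1-bromo-1-(oxetan-3-ylidene)pent-4-yn-2-yl]oxy}dimethylsilane
Conditions: TBSCl, imidazole, DMF, 25 °C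
Reagents that add atoms: tert-butyldimethylsilyl chloride (CC(C)(C)[Si](C)(C)Cl)
Why: Standard silylation under basic conditions; the silyl ether blocks O8, so that later only O6 can open the oxetane, and it should survive the organolithium, hydride, palladium and chromium steps.

Step 5
Reactants: 6 tert-butyl{[(2S)-1-bromo-1-(oxetan-3-ylidene)pent-4-yn-2-yl]oxy}dimethylsilane
Product: 8 tert-butyl{[(2S,4E)-1-bromo-5-iodo-4-methyl-1-(oxetan-3-ylidene)pent-4-en-2-yl]oxy}dimethylsilane, via alkenyldimethylalane 7 (not isolated)
Conditions: AlMe3, Cp2ZrCl2 (20 mol %), H2O (1 equiv), CH2Cl2, −25 °C; NIS, THF, −25 → 0 °C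
Reagents that add atoms: trimethylaluminium (C[Al](C)C); N-iodosuccinimide (O=C1CCC(=O)N1I)
Why: Zirconium-catalysed syn-carboalumination of the terminal alkyne (Negishi carboalumination) places methyl on C10 and aluminium on C1 on the same side, and iodinolysis with retention gives the E-iodoalkene; the hindered alkenyl bromide is inert, and NIS is used instead of iodine so that no aluminium iodide is formed next to the oxetane.

Step 6
Reactants: 8 tert-butyl{[(2S,4E)-1-bromo-5-iodo-4-methyl-1-(oxetan-3-ylidene)pent-4-en-2-yl]oxy}dimethylsilane
Product: 9 tert-butyl{[(2S,4E)-1-bromo-4-methyl-1-(oxetan-3-ylidene)hepta-4,6-dien-2-yl]oxy}dimethylsilane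
Conditions: CH2=CHSnBu3, Pd(PPh3)4 (5 mol %), CuI, DMF, 25 °C
Reagents that add atoms: tributyl(vinyl)stannane (CCCC[Sn](CCCC)(CCCC)C=C)
Why: Stille coupling with retention of alkene geometry forms C1–C2 and the E-diene; oxidative addition of zerovalent palladium to the unhindered alkenyl iodide should be far faster than to the tetrasubstituted alkenyl bromide at room temperature.

Step 7
Reactants: 10 but-2-ynoic acid
Product: 11 N-methoxy-N-methylbut-2-ynamide
Conditions: MeNHOMe·HCl, EDC·HCl, i-Pr2NEt, CH2Cl2, 0 → 25 °C
Reagents that add atoms: N,O-dimethylhydroxylamine hydrochloride (CNOC.Cl)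
Why: Carbodiimide amide coupling; the Weinreb amide is needed so that the alkenyllithium of step 8 adds only once.

Step 8
Reactants: 9 tert-butyl{[(2S,4E)-1-bromo-4-methyl-1-(oxetan-3-ylidene)hepta-4,6-dien-2-yl]oxy}dimethylsilane; 11 N-methoxy-N-methylbut-2-ynamide
Product: 13 (6S,8E)-6-[(tert-butyldimethylsilyl)oxy]-8-methyl-5-(oxetan-3-ylidene)undeca-8,10-dien-2-yn-4-one, via alkenyllithium 12 (not isolated)
Conditions: t-BuLi (2 equiv), Et2O, −78 °C; 11, −78 → −40 °C; aq NH4Cl
Reagents that add atoms: none
Why: Bromine–lithium exchange followed by Weinreb acylation forms C6–C7; the chelated tetrahedral intermediate prevents a second addition, and exchange at −78 °C should outrun attack on the diene or elimination of the β-silyloxy group.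

Step 9
Reactants: 13 (6S,8E)-6-[(tert-butyldimethylsilyl)oxy]-8-methyl-5-(oxetan-3-ylidene)undeca-8,10-dien-2-yn-4-one
Product: 14 (4R,6S,8E)-6-[(tert-butyldimethylsilyl)oxy]-8-methyl-5-(oxetan-3-ylidene)undeca-8,10-dien-2-yn-4-ol
Conditions: (S)-Me-CBS oxazaborolidine (0.5 equiv), catecholborane, toluene, −78 °C
Reagents that add atoms: none
Why: CBS reduction under reagent control; the fully substituted alkenyl group acts as the large and the propynyl group as the small substituent, so the (S)-catalyst should give the 4R carbinol (C6 of the target), and catecholborane does not hydroborate the diene at this temperature.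

Step 10
Reactants: 14 (4R,6S,8E)-6-[(tert-butyldimethylsilyl)oxy]-8-methyl-5-(oxetan-3-ylidene)undeca-8,10-dien-2-yn-4-ol
Product: 16 (2Z,4R,6S,8E)-6-[(tert-butyldimethylsilyl)oxy]-2-iodo-8-methyl-5-(oxetan-3-ylidene)undeca-2,8,10-trien-4-ol, via cyclic alkenylalanate 15 (not isolated)
Conditions: NaAlH2(OCH2CH2OCH3)2, THF, 0 → 25 °C; NIS, −78 °C
Reagents that add atoms: N-iodosuccinimide (O=C1CCC(=O)N1I)
Why: Hydroxyl-directed trans-hydroalumination of the propargylic alcohol puts aluminium on the distal carbon C4 in a five-membered alkoxyaluminate, and iodinolysis with retention gives the Z-iodoalkene with C6 and iodine cis; C6 is not touched and no epimerisable aldehyde is involved.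

Step 11
Reactants: 16 (2Z,4R,6S,8E)-6-[(tert-butyldimethylsilyl)oxy]-2-iodo-8-methyl-5-(oxetan-3-ylidene)undeca-2,8,10-trien-4-ol
Product: 17 {(5R)-4-[(1S,3E)-1-[(tert-butyldimethylsilyl)oxy]-3-methylhexa-3,5-dien-1-yl]-5-[(Z)-2-iodoprop-1-en-1-yl]-2,5-dihydrofuran-3-yl}methanol
Conditions: (PhO)2P(O)OH (10 mol %), toluene, 25 °C
Reagents that add atoms: none
Why: Acid-catalysed intramolecular opening of an oxetane by a tethered hydroxyl (5-exo-tet SN2 at the allylic CH2), the known ring expansion of hydroxy-oxetanes to five-membered ethers that releases a CH2OH group; only the CH2 cis to C6 is within reach, so C12 and C13 are differentiated by geometry, O8 is silylated, and C6 keeps its configuration because its C–O bond is not broken.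

Step 12
Reactants: 17 {(5R)-4-[(1S,3E)-1-[(tert-butyldimethylsilyl)oxy]-3-methylhexa-3,5-dien-1-yl]-5-[(Z)-2-iodoprop-1-en-1-yl]-2,5-dihydrofuran-3-yl}methanol
Product: 19 [(4S,6E,10Z,11aR)-4-[(tert-butyldimethylsilyl)oxy]-6,10-dimethyl-2,4,5,8,9,11a-hexahydrocyclodeca[b]furan-3-yl]methanol, via B-alkyl-9-BBN borane 18 (not isolated)
Conditions: 9-BBN (3 equiv), THF, 25 °C; then slow addition to Pd(dppf)Cl2 (20 mol %), AsPh3, Cs2CO3, DMF/THF/H2O, 50 °C, 1 mM
Reagents that add atoms: none
Why: 9-BBN adds to the monosubstituted C2=C3 alkene with boron on C3, after the free C13 hydroxyl has consumed one B–H as a borinate that is hydrolysed again in the aqueous coupling medium. Zerovalent palladium formed from Pd(dppf)Cl2 inserts into the C4–I bond with retention, the hydroxo- or carbonato-borate transfers the primary alkyl group to palladium, and reductive elimination forms C3–C4 with the Z geometry of C4=C5 intact. The closest known reaction type is the B-alkyl Suzuki–Miyaura macrocyclisation of an alkenyl iodide with a 9-BBN-derived alkylborane. The ten-membered ring closes at the metal: transmetalation gives an eleven-membered palladacycle and C(sp3)–C(sp2) reductive elimination contracts it to the carbocycle, so this is not a polar exo or endo attack. No stereocentre is formed; C6 and C8 are spectators, and in the dihydrofuran H6 is not acidic, which is why the lactone carbonyl is introduced only afterwards. The step needs hydroboration of the terminal alkene only, which the steric demand of 9-BBN secures against the tri- and tetrasubstituted alkenes and the iodoalkene. It also needs cyclisation over oligomerisation, which slow addition at high dilution secures. The Z-iodoalkene, the E-alkene and the dihydrofuran are rigid, so only the C2–C3 link has to fold.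

Step 13
Reactants: 19 [(4S,6E,10Z,11aR)-4-[(tert-butyldimethylsilyl)oxy]-6,10-dimethyl-2,4,5,8,9,11a-hexahydrocyclodeca[b]furan-3-yl]methanol
Product: 20 [(4S,6E,10Z,11aR)-4-[(tert-butyldimethylsilyl)oxy]-6,10-dimethyl-2,4,5,8,9,11a-hexahydrocyclodeca[b]furan-3-yl]methyl acetate
Conditions: Ac2O, pyridine, DMAP (cat.), CH2Cl2, 0 °C
Reagents that add atoms: acetic anhydride (CC(=O)OC(C)=O)
Why: Acylation of the only free hydroxyl; the acetate is the final C13 group and, being an ester, deactivates the C13–H bonds toward the oxidation that follows.

Step 14
Reactants: 20 [(4S,6E,10Z,11aR)-4-[(tert-butyldimethylsilyl)oxy]-6,10-dimethyl-2,4,5,8,9,11a-hexahydrocyclodeca[b]furan-3-yl]methyl acetate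
Product: 21 [(4S,6E,10Z,11aR)-4-[(tert-butyldimethylsilyl)oxy]-6,10-dimethyl-2-oxo-2,4,5,8,9,11a-hexahydrocyclodeca[b]furan-3-yl]methyl acetate
Conditions: CrO3, 3,5-dimethylpyrazole, CH2Cl2, −20 °C
Reagents that add atoms: chromium trioxide (O=[Cr](=O)=O)
Why: Chromium trioxide–dimethylpyrazole allylic oxidation of a cyclic allyl ether, the standard conversion of a 2,5-dihydrofuran into a butenolide; the ring CH2 (C12) is allylic and α to oxygen and less hindered than the tertiary C6–H, whose bond lies near the nodal plane of C4=C5, and the carbocyclic allylic CH2 groups lack the oxygen activation.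

Step 15
Reactants: 21 [(4S,6E,10Z,11aR)-4-[(tert-butyldimethylsilyl)oxy]-6,10-dimethyl-2-oxo-2,4,5,8,9,11a-hexahydrocyclodeca[b]furan-3-yl]methyl acetate
Product: 22 (1R,6R,8S,10R)-13-acetoxy-8-[(tert-butyldimethylsilyl)oxy]-1,10-epoxygermacra-4Z,7(11)-dien-12,6-olide
Conditions: dimethyldioxirane (1.05 equiv) in acetone, CH2Cl2, −40 → 0 °C
Reagents that add atoms: dimethyldioxirane (CC1(C)OO1)
Why: Concerted electrophilic epoxidation under neutral conditions; C1=C10 is the most electron-rich alkene (C4=C5 is deactivated by the allylic lactone oxygen and C7=C11 is conjugated to the carbonyl), and attack on the peripheral face of the conformer that turns C14 away from the bulky C8 silyloxy group should give the 1R,10R trans-epoxide.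

Step 16
Reactants: 22 (1R,6R,8S,10R)-13-acetoxy-8-[(tert-butyldimethylsilyl)oxy]-1,10-epoxygermacra-4Z,7(11)-dien-12,6-olide
Product: 23 (1R,6R,8S,10R)-13-acetoxy-1,10-epoxy-8-hydroxygermacra-4Z,7(11)-dien-12,6-olide
Conditions: Et3N·3HF, THF, 25 °C
Reagents that add atoms: none
Why: Fluoride desilylation with a buffered, nearly neutral reagent, chosen so that neither the epoxide (acid) nor H6 and the acetate (base) are endangered.

Step 17
Reactants: 23 (1R,6R,8S,10R)-13-acetoxy-1,10-epoxy-8-hydroxygermacra-4Z,7(11)-dien-12,6-olide
Product: 24 (1R,4R,5S,6S,8S,10R)-13-acetoxy-1,10:4,5-diepoxy-8-hydroxygermacr-7(11)-en-12,6-olide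
Conditions: VO(acac)2 (5 mol %), t-BuOOH, CH2Cl2, 0 → 25 °C
Reagents that add atoms: tert-butyl hydroperoxide (CC(C)(C)OO)
Why: Vanadium-catalysed hydroxyl-directed epoxidation; the C8 alkoxide holds the vanadium peroxide over the face of C4=C5 that is syn to C7 and C8, which is the face needed for 4R,5S beside 6S and the one an undirected oxidant is expected to avoid; the cis geometry of the alkene is carried into the epoxide and the conjugated C7=C11 alkene is too electron-poor to react.

Step 18
Reactants: 25 [(2R)-2-methyloxiran-2-yl]methanol
Product: 26 (2S)-2-methyloxirane-2-carboxylic acid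
Conditions: RuCl3 (2 mol %), NaIO4, CCl4/MeCN/H2O, 0 → 25 °C
Reagents that add atoms: sodium periodate ([Na+].[O-]I(=O)(=O)=O); water (O)
Why: Ruthenium tetroxide oxidation of an epoxy alcohol to the epoxy acid; the stereocentre is not involved, and the descriptor changes from R to S only because the carboxyl group outranks the ring CH2.

Step 19
Reactants: 24 (1R,4R,5S,6S,8S,10R)-13-acetoxy-1,10:4,5-diepoxy-8-hydroxygermacr-7(11)-en-12,6-olide; 26 (2S)-2-methyloxirane-2-carboxylic acid
Product: 28 (1R,4R,5S,6S,8S,10R)-13-acetoxy-1,10:4,5-diepoxy-8-{[(2S)-2-methyloxirane-2-carbonyl]oxy}germacr-7(11)-en-12,6-olide, via mixed trichlorobenzoic anhydride 27 (not isolated)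
Conditions: 26, 2,4,6-Cl3C6H2COCl, Et3N, THF, 0 °C; then 24, DMAP, toluene, 0 → 25 °C
Reagents that add atoms: none
Why: Yamaguchi esterification; acylation at oxygen keeps the C8 configuration, and the alcohol meets only DMAP, a weak base, which should limit deprotonation at C6.

## Compound list

1 | oxetan-3-one | O=C1COC1 | starting material
2 | 3-(dibromomethylidene)oxetane | BrC(Br)=C1COC1 | intermediate
3 | [bromo(oxetan-3-ylidene)methyl]lithium (lithium carbenoid) | [Li]C(Br)=C1COC1 | intermediate (not isolated)
4 | 2-bromo-2-(oxetan-3-ylidene)acetaldehyde | O=CC(Br)=C1COC1 | intermediate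
5 | (2S)-1-bromo-1-(oxetan-3-ylidene)pent-4-yn-2-ol | C#CC[C@H](O)C(Br)=C1COC1 | intermediate
6 | tert-butyl{[(2S)-1-bromo-1-(oxetan-3-ylidene)pent-4-yn-2-yl]oxy}dimethylsilane | C#CC[C@H](O[Si](C)(C)C(C)(C)C)C(Br)=C1COC1 | intermediate
7 | (E)-alkenyldimethylalane from 6 | C[Al](C)/C=C(C)/C[C@H](O[Si](C)(C)C(C)(C)C)C(Br)=C1COC1 | intermediate (not isolated)
8 | tert-butyl{[(2S,4E)-1-bromo-5-iodo-4-methyl-1-(oxetan-3-ylidene)pent-4-en-2-yl]oxy}dimethylsilane | I/C=C(C)/C[C@H](O[Si](C)(C)C(C)(C)C)C(Br)=C1COC1 | intermediate
9 | tert-butyl{[(2S,4E)-1-bromo-4-methyl-1-(oxetan-3-ylidene)hepta-4,6-dien-2-yl]oxy}dimethylsilane | C=C/C=C(C)/C[C@H](O[Si](C)(C)C(C)(C)C)C(Br)=C1COC1 | intermediate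
10 | but-2-ynoic acid | CC#CC(=O)O | starting material
11 | N-methoxy-N-methylbut-2-ynamide | CC#CC(=O)N(C)OC | intermediate
12 | alkenyllithium from 9 | C=C/C=C(C)/C[C@H](O[Si](C)(C)C(C)(C)C)C([Li])=C1COC1 | intermediate (not isolated)
13 | (6S,8E)-6-[(tert-butyldimethylsilyl)oxy]-8-methyl-5-(oxetan-3-ylidene)undeca-8,10-dien-2-yn-4-one | C=C/C=C(C)/C[C@H](O[Si](C)(C)C(C)(C)C)C(C(=O)C#CC)=C1COC1 | intermediate
14 | (4R,6S,8E)-6-[(tert-butyldimethylsilyl)oxy]-8-methyl-5-(oxetan-3-ylidene)undeca-8,10-dien-2-yn-4-ol | C=C/C=C(C)/C[C@H](O[Si](C)(C)C(C)(C)C)C([C@H](O)C#CC)=C1COC1 | intermediate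
15 | sodium cyclic alkenylalanate (1,2-oxaluminol-3-ene) from 14 | [Na+].COCCO[Al-]1(OCCOC)O[C@@H](C(=C2COC2)[C@H](C/C(C)=C/C=C)O[Si](C)(C)C(C)(C)C)C=C1C | intermediate (not isolated)
16 | (2Z,4R,6S,8E)-6-[(tert-butyldimethylsilyl)oxy]-2-iodo-8-methyl-5-(oxetan-3-ylidene)undeca-2,8,10-trien-4-ol | C=C/C=C(C)/C[C@H](O[Si](C)(C)C(C)(C)C)C([C@H](O)/C=C(C)\I)=C1COC1 | intermediate
17 | {(5R)-4-[(1S,3E)-1-[(tert-butyldimethylsilyl)oxy]-3-methylhexa-3,5-dien-1-yl]-5-[(Z)-2-iodoprop-1-en-1-yl]-2,5-dihydrofuran-3-yl}methanol | C=C/C=C(C)/C[C@H](O[Si](C)(C)C(C)(C)C)C1=C(CO)CO[C@@H]1/C=C(C)\I | intermediate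
18 | B-alkyl-9-BBN borane from 17 (boron on C3, C13 oxygen as 9-BBN borinate) | I/C(C)=C\[C@H]1OCC(COB2C3CCCC2CCC3)=C1[C@H](C/C(C)=C/CCB1C2CCCC1CCC2)O[Si](C)(C)C(C)(C)C | intermediate (not isolated)
19 | [(4S,6E,10Z,11aR)-4-[(tert-butyldimethylsilyl)oxy]-6,10-dimethyl-2,4,5,8,9,11a-hexahydrocyclodeca[b]furan-3-yl]methanol | CC(C)(C)[Si](C)(C)O[C@H]1C/C(C)=C/CC/C(C)=C\[C@H]2OCC(CO)=C12 | intermediate
20 | [(4S,6E,10Z,11aR)-4-[(tert-butyldimethylsilyl)oxy]-6,10-dimethyl-2,4,5,8,9,11a-hexahydrocyclodeca[b]furan-3-yl]methyl acetate | CC(=O)OCC1=C2[C@@H](O[Si](C)(C)C(C)(C)C)C/C(C)=C/CC/C(C)=C\[C@H]2OC1 | intermediate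
21 | [(4S,6E,10Z,11aR)-4-[(tert-butyldimethylsilyl)oxy]-6,10-dimethyl-2-oxo-2,4,5,8,9,11a-hexahydrocyclodeca[b]furan-3-yl]methyl acetate | CC(=O)OCC1=C2[C@@H](O[Si](C)(C)C(C)(C)C)C/C(C)=C/CC/C(C)=C\[C@H]2OC1=O | intermediate
22 | (1R,6R,8S,10R)-13-acetoxy-8-[(tert-butyldimethylsilyl)oxy]-1,10-epoxygermacra-4Z,7(11)-dien-12,6-olide | CC(=O)OCC1=C2[C@@H](O[Si](C)(C)C(C)(C)C)C[C@@]3(C)O[C@@H]3CC/C(C)=C\[C@H]2OC1=O | intermediate
23 | (1R,6R,8S,10R)-13-acetoxy-1,10-epoxy-8-hydroxygermacra-4Z,7(11)-dien-12,6-olide | CC(=O)OCC1=C2[C@@H](O)C[C@@]3(C)O[C@@H]3CC/C(C)=C\[C@H]2OC1=O | intermediate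
24 | (1R,4R,5S,6S,8S,10R)-13-acetoxy-1,10:4,5-diepoxy-8-hydroxygermacr-7(11)-en-12,6-olide | CC(=O)OCC1=C2[C@@H](O)C[C@@]3(C)O[C@@H]3CC[C@@]3(C)O[C@H]3[C@H]2OC1=O | intermediate
25 | [(2R)-2-methyloxiran-2-yl]methanol | OC[C@]1(C)CO1 | starting material
26 | (2S)-2-methyloxirane-2-carboxylic acid | OC(=O)[C@]1(C)CO1 | intermediate
27 | (2S)-2-methyloxirane-2-carboxylic 2,4,6-trichlorobenzoic anhydride | O=C(OC(=O)[C@]1(C)CO1)c1c(Cl)cc(Cl)cc1Cl | intermediate (not isolated)
28 | (1R,4R,5S,6S,8S,10R)-13-acetoxy-1,10:4,5-diepoxy-8-{[(2S)-2-methyloxirane-2-carbonyl]oxy}germacr-7(11)-en-12,6-olide | CC(=O)OCC1=C2[C@@H](OC(=O)[C@]3(C)CO3)C[C@@]3(C)O[C@@H]3CC[C@@]3(C)O[C@H]3[C@H]2OC1=O | target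

## Step count and least certain steps

Total: 19 steps. Longest linear sequence: 17 steps (steps 1–6, 8–17 and 19); steps 7 and 18 are one-step side branches.

Step 12 (key step). The likely failure is oligomerisation, or protodeboronation and β-hydride elimination, if transmetalation into a strained ten-membered transition state is slow. Fallback: from 17, hydroboration with 9-BBN followed by iodinolysis of the borane (I2, NaOMe) would give the primary iodide {(5R)-4-[(1S,3E)-1-[(tert-butyldimethylsilyl)oxy]-6-iodo-3-methylhex-3-en-1-yl]-5-[(Z)-2-iodoprop-1-en-1-yl]-2,5-dihydrofuran-3-yl}methanol F1. An intramolecular nickel-catalysed reductive coupling of its two carbon–iodine bonds (NiBr2·glyme, 4,4'-di-tert-butyl-2,2'-bipyridine, Mn, DMA, high dilution) would then form the same C3–C4 bond without base or an organoboron intermediate and return to 19.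

Step 17. The likely failure is oxidation of the allylic C8 carbinol to the enone in competition with oxygen transfer, or delivery to the other face if the ring sits in a conformation other than the assumed one. Fallback: from 22, with the silyl ether kept, bromohydrin formation (NBS, aqueous THF, CaCO3) should place bromine on the exposed face at C5 and water on the inner face at the tertiary C4, giving the bromohydrin F2. Silver oxide (Ag2O) would close the epoxide with inversion at C5 to the silyl-protected bis-epoxide F3, whose C4–C5 oxygen lies on the face opposite to the one a direct oxidant prefers. Desilylation as in step 16 would then give 24.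

Step 15. The likely failure is poor discrimination between the two ring alkenes, with C4=C5 epoxidised from its exposed, unwanted face, or poor facial selectivity at C1=C10. Fallback: the order is reversed. From 21, desilylation (Et3N·3HF) would give the dienol F4. Directed epoxidation (VO(acac)2, t-BuOOH) would give the 4,5-epoxy alcohol F5. Esterification with 26 as in step 19 would give the ester F6. A final treatment with dimethyldioxirane, with only one nucleophilic alkene left and the C8 ester as the steric bias, would lead to 28.

Step 14. The likely failure is hydrogen abstraction at the tertiary, doubly activated C6–H or at other allylic positions, leading to ring cleavage or aromatisation, or over-oxidation. Fallback: from 20, copper-catalysed peroxidation α to the ring oxygen (CuI cat., t-BuOOH, MeCN) would give the mixed peroxy acetal F7 (both C12 epimers). A Kornblum–DeLaMare fragmentation with Et3N would convert it into the lactone 21 without any chromium reagent.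

Step 11. The likely failure is ionisation of the doubly allylic C6–O bond under acid, with loss of configuration, or loss of the silyl group. Fallback: from 16, nucleophilic opening of the oxetane with MgI2 in Et2O would give the allylic iodide F8. The regioisomer iodinated on the other CH2 can only revert to 16 on treatment with base. K2CO3 in MeCN would then close the dihydrofuran by Williamson displacement and return to 17.

Step 5. The likely failure is opening of the oxetane by Lewis-acidic aluminium species during carboalumination or quench. Fallback: from 6, copper-catalysed methylboration of the alkyne (CuCl, 4,5-bis(diphenylphosphino)-9,9-dimethylxanthene, B2pin2, MeI, NaOt-Bu, THF) would give the (E)-alkenylboronate F9 under basic, non-Lewis-acidic conditions. Suzuki coupling with vinyl bromide (Pd(dppf)Cl2, K3PO4, THF/H2O) would give 9 directly and bypass 8.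

## Further compounds

F1 | step 12 | {(5R)-4-[(1S,3E)-1-[(tert-butyldimethylsilyl)oxy]-6-iodo-3-methylhex-3-en-1-yl]-5-[(Z)-2-iodoprop-1-en-1-yl]-2,5-dihydrofuran-3-yl}methanol | ICC/C=C(C)/C[C@H](O[Si](C)(C)C(C)(C)C)C1=C(CO)CO[C@@H]1/C=C(C)\I
F2 | step 17 | (1R,4R,5R,6S,8S,10R)-13-acetoxy-5-bromo-8-[(tert-butyldimethylsilyl)oxy]-1,10-epoxy-4-hydroxygermacr-7(11)-en-12,6-olide (bromine anti to the C4 hydroxyl) | CC(=O)OCC1=C2[C@@H](O[Si](C)(C)C(C)(C)C)C[C@@]3(C)O[C@@H]3CC[C@@](C)(O)[C@H](Br)[C@H]2OC1=O
F3 | step 17 | (1R,4R,5S,6S,8S,10R)-13-acetoxy-8-[(tert-butyldimethylsilyl)oxy]-1,10:4,5-diepoxygermacr-7(11)-en-12,6-olide | CC(=O)OCC1=C2[C@@H](O[Si](C)(C)C(C)(C)C)C[C@@]3(C)O[C@@H]3CC[C@@]3(C)O[C@H]3[C@H]2OC1=O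
F4 | step 15 | (6R,8S)-13-acetoxy-8-hydroxygermacra-1(10)E,4Z,7(11)-trien-12,6-olide | CC(=O)OCC1=C2[C@@H](O)C/C(C)=C/CC/C(C)=C\[C@H]2OC1=O
F5 | step 15 | (4R,5S,6S,8S)-13-acetoxy-4,5-epoxy-8-hydroxygermacra-1(10)E,7(11)-dien-12,6-olide | CC(=O)OCC1=C2[C@@H](O)C/C(C)=C/CC[C@@]3(C)O[C@H]3[C@H]2OC1=O
F6 | step 15 | (4R,5S,6S,8S)-13-acetoxy-4,5-epoxy-8-{[(2S)-2-methyloxirane-2-carbonyl]oxy}germacra-1(10)E,7(11)-dien-12,6-olide | CC(=O)OCC1=C2[C@@H](OC(=O)[C@]3(C)CO3)C/C(C)=C/CC[C@@]3(C)O[C@H]3[C@H]2OC1=O
F7 | step 14 | [(4S,6E,10Z,11aR)-2-(tert-butylperoxy)-4-[(tert-butyldimethylsilyl)oxy]-6,10-dimethyl-2,4,5,8,9,11a-hexahydrocyclodeca[b]furan-3-yl]methyl acetate (both C2 epimers) | CC(=O)OCC1=C2[C@@H](O[Si](C)(C)C(C)(C)C)C/C(C)=C/CC/C(C)=C\[C@H]2OC1OOC(C)(C)C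
F8 | step 11 | (2Z,4R,6S,8E)-6-[(tert-butyldimethylsilyl)oxy]-5-[1-hydroxy-3-iodopropan-2-ylidene]-2-iodo-8-methylundeca-2,8,10-trien-4-ol (CH2I cis to the C4 carbinol) | C=C/C=C(C)/C[C@H](O[Si](C)(C)C(C)(C)C)/C(=C(/CI)CO)[C@H](O)/C=C(C)\I
F9 | step 5 | tert-butyl{[(2S,4E)-1-bromo-4-methyl-1-(oxetan-3-ylidene)-5-(4,4,5,5-tetramethyl-1,3,2-dioxaborolan-2-yl)pent-4-en-2-yl]oxy}dimethylsilane | CC1(C)OB(OC1(C)C)/C=C(C)/C[C@H](O[Si](C)(C)C(C)(C)C)C(Br)=C1COC1
A1 | alternative 1 | ten-membered 1(10)E-en-5-one with C4 tertiary alcohol, C6 PMB, C7 TES and C8 TBS ethers | C[C@@]1(O)CC/C=C(C)/C[C@H](O[Si](C)(C)C(C)(C)C)[C@@H](O[Si](CC)(CC)CC)[C@H](OCc2ccc(OC)cc2)C1=O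
A2 | alternative 2 | cyclodeca-1(10)E,4Z-dien-8-ol with C6 PMB and C7 TES ethers | O[C@H]1C/C(C)=C/CC/C(C)=C\[C@@H](OCc2ccc(OC)cc2)[C@@H]1O[Si](CC)(CC)CC
A3 | alternative 3 | 13-acetoxy-1(10)E,4Z-dien-6,12-olide C8 TBS ether (same structure as 21) | CC(=O)OCC1=C2[C@@H](O[Si](C)(C)C(C)(C)C)C/C(C)=C/CC/C(C)=C\[C@H]2OC1=O
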